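**Plan**

- Retrosynthesis: the two ring C–O bonds are cut first (C2-symmetric 1,4-diol), then the bond from one benzylic CH2 to ring C3, then the bond from the other benzylic carbon to ring C4; a butenolide remains.
- Enabling feature: C3 and C4 are adjacent oxolane carbons, each flanked by an O–CH2 (C2, C5). With C2 raised to a lactone C=O and C5 to a chiral acetal, C4 becomes a Michael acceptor carbon and C3 the enolate carbon that follows from it.
- Forward: aryl dithiane (masked benzyl anion) → one-pot conjugate addition at C4 and enolate benzylation at C3 → desulfurization → LiAlH4 to the diol (carbonyl and auxiliary leave) → Mitsunobu closure of the oxolane last.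
- Stereochemistry: the (5R) acetal carbon (l-menthol series) directs C4 (anti), and C4 directs C3 (anti). The acetal centre is erased on reduction, which leaves (3R,4R).

Key step: step 2

Assumption: (5R)-5-(l-menthyloxy)furan-2(5H)-one and 3,4-dimethoxybenzyl bromide are taken as purchasable; the former is otherwise the crystalline l-menthyl acetal of 5-hydroxyfuran-2(5H)-one (furfural, singlet oxygen), and the latter is used freshly purified.

Step 1
Reactants: 1 3,4-dimethoxybenzaldehyde; 2 propane-1,3-dithiol
Product: 3 2-(3,4-dimethoxyphenyl)-1,3-dithiane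
Conditions: BF3·OEt2 (cat.), CH2Cl2, 0 °C to rt
Reagents that add atoms: none
Why: BF3-catalysed dithioacetalisation of the aromatic aldehyde should proceed cleanly and installs the 1,3-dithiane that makes the future benzylic carbon a carbanion (umpolung) for the key step.

Step 2
Reactants: 3 2-(3,4-dimethoxyphenyl)-1,3-dithiane; 4 (5R)-5-{[(1R,2S,5R)-2-isopropyl-5-methylcyclohexyl]oxy}furan-2(5H)-one [(5R)-5-(l-menthyloxy)butenolide]; 5 3,4-dimethoxybenzyl bromide
Product: 8 (3R,4R,5R)-3-(3,4-dimethoxybenzyl)-4-[2-(3,4-dimethoxyphenyl)-1,3-dithian-2-yl]-5-(l-menthyloxy)dihydrofuran-2(3H)-one (all-trans: C3 benzyl anti to C4 dithianyl, C4 dithianyl anti to C5 menthyloxy), via lithiated dithiane 6 (not isolated), via lithium enolate 7 (not isolated)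
Conditions: n-BuLi, THF, −78 to −20 °C; then 4, −78 °C; then 5, DMPU, −78 °C to rt; aq. NH4Cl
Reagents that add atoms: none
Why: n-BuLi deprotonates C2 of the dithiane, and the soft, aryl- and sulfur-stabilised carbanion 6 adds in a 1,4 sense to C4 of butenolide 4 to give lithium enolate 7, whose C3 then displaces bromide from 5 in an SN2 reaction, which forms the bond between the benzylic CH2 and the future ring C3 and joins the two aryl-bearing halves. The closest known reaction type is the tandem Michael addition–enolate alkylation (three-component coupling) of γ-alkoxybutenolides with lithiated dithioacetals and benzylic halides. No ring is closed in this step; the five-membered lactone acetal is carried through intact. The new stereocentre at C4 is controlled by the C5 acetal centre, because the nucleophile attacks the ring face anti to the menthyloxy group, and the new stereocentre at C3 is controlled by C4, because the electrophile enters anti to the bulky dithianyl group, so that the 3,4-trans relation and the absolute configuration both derive from the (5R) acetal. The step needs 1,4- over 1,2-addition, which the delocalised hindered carbanion and the unsubstituted β-carbon should secure, and C-alkylation ahead of proton transfer, which the reactive benzylic bromide and DMPU should secure.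

Step 3
Reactants: 8 (3R,4R,5R)-3-(3,4-dimethoxybenzyl)-4-[2-(3,4-dimethoxyphenyl)-1,3-dithian-2-yl]-5-(l-menthyloxy)dihydrofuran-2(3H)-one
Product: 9 (3R,4R,5R)-3,4-bis(3,4-dimethoxybenzyl)-5-(l-menthyloxy)dihydrofuran-2(3H)-one
Conditions: Raney Ni (W-2, excess), EtOH–THF, reflux
Reagents that add atoms: none
Why: Raney nickel hydrogenolysis of the four C–S bonds (reductive desulfurization of a dithioacetal) should turn the dithiane carbon into the second benzylic CH2 without touching the lactone acetal or the aryl ethers, and the only epimerizable centre (C3, α to the carbonyl) already holds its thermodynamically preferred all-trans arrangement.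

Step 4
Reactants: 9 (3R,4R,5R)-3,4-bis(3,4-dimethoxybenzyl)-5-(l-menthyloxy)dihydrofuran-2(3H)-one
Product: 10 (2R,3R)-2,3-bis(3,4-dimethoxybenzyl)butane-1,4-diol
Conditions: LiAlH4, THF, 0 °C to rt; then H2O, aq. NaOH
Reagents that add atoms: none
Why: Hydride reduction of the lactone opens the ring, the freed hemiacetal alkoxide at C5 expels menthoxide and the resulting aldehyde is reduced as well (LiAlH4 reduction of a γ-alkoxy lactone to a 1,4-diol), which removes carbonyl and auxiliary in one operation while the two stereocentres should be kept because the transient aldehydes are reduced faster than they enolize.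

Step 5
Reactants: 10 (2R,3R)-2,3-bis(3,4-dimethoxybenzyl)butane-1,4-diol
Product: 11 (3R,4R)-3,4-bis(3,4-dimethoxybenzyl)tetrahydrofuran (trans)
Conditions: PPh3, DIAD, THF, 0 °C to rt
Reagents that add atoms: none
Why: Mitsunobu cyclodehydration should activate one of the two homotopic primary hydroxyls as an oxyphosphonium ion, which the other displaces in a 5-exo-tet SN2 reaction, closing the oxolane without touching C3 or C4.

**Compound list**

1 | 3,4-dimethoxybenzaldehyde | COc1ccc(C=O)cc1OC | starting material
2 | propane-1,3-dithiol | SCCCS | starting material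
3 | 2-(3,4-dimethoxyphenyl)-1,3-dithiane | COc1ccc(C2SCCCS2)cc1OC | intermediate
4 | (5R)-5-{[(1R,2S,5R)-2-isopropyl-5-methylcyclohexyl]oxy}furan-2(5H)-one | O=C1C=C[C@H](O[C@@H]2C[C@H](C)CC[C@H]2C(C)C)O1 | starting material
5 | 3,4-dimethoxybenzyl bromide | COc1ccc(CBr)cc1OC | starting material
6 | 2-lithio-2-(3,4-dimethoxyphenyl)-1,3-dithiane | [Li]C1(c2ccc(OC)c(OC)c2)SCCCS1 | intermediate
7 | lithium (4R,5R)-4-[2-(3,4-dimethoxyphenyl)-1,3-dithian-2-yl]-5-(l-menthyloxy)-4,5-dihydrofuran-2-olate | [Li]OC1=C[C@@H](C2(c3ccc(OC)c(OC)c3)SCCCS2)[C@H](O[C@@H]2C[C@H](C)CC[C@H]2C(C)C)O1 | intermediate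
8 | (3R,4R,5R)-3-(3,4-dimethoxybenzyl)-4-[2-(3,4-dimethoxyphenyl)-1,3-dithian-2-yl]-5-(l-menthyloxy)dihydrofuran-2(3H)-one | O=C1[C@H](Cc2ccc(OC)c(OC)c2)[C@@H](C2(c3ccc(OC)c(OC)c3)SCCCS2)[C@H](O[C@@H]2C[C@H](C)CC[C@H]2C(C)C)O1 | intermediate
9 | (3R,4R,5R)-3,4-bis(3,4-dimethoxybenzyl)-5-(l-menthyloxy)dihydrofuran-2(3H)-one | O=C1[C@H](Cc2ccc(OC)c(OC)c2)[C@@H](Cc2ccc(OC)c(OC)c2)[C@H](O[C@@H]2C[C@H](C)CC[C@H]2C(C)C)O1 | intermediate
10 | (2R,3R)-2,3-bis(3,4-dimethoxybenzyl)butane-1,4-diol | OC[C@H](Cc1ccc(OC)c(OC)c1)[C@@H](Cc1ccc(OC)c(OC)c1)CO | intermediate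
11 | (3R,4R)-3,4-bis(3,4-dimethoxybenzyl)tetrahydrofuran | COc1ccc(C[C@H]2COC[C@@H]2Cc2ccc(OC)c(OC)c2)cc1OC | target

**Step count**

Total steps: 5. Longest linear sequence: 5 steps (1 → 3 → 8 → 9 → 10 → 11).

**Steps most likely to fail**

Step 2. The enolate flanked by the quaternary dithianyl carbon may be protonated or O-alkylated faster than it is C-benzylated, so that the one-pot sequence stops after the conjugate addition. The fallback separates the two bond formations and alkylates a less hindered enolate. It sets out from 3 and 4: the conjugate addition is run as before (through 6 and 7) but quenched with aq. NH4Cl to give the Michael adduct (4R,5R)-4-[2-(3,4-dimethoxyphenyl)-1,3-dithian-2-yl]-5-(l-menthyloxy)dihydrofuran-2(3H)-one F1. Raney nickel desulfurization should give (4R,5R)-4-(3,4-dimethoxybenzyl)-5-(l-menthyloxy)dihydrofuran-2(3H)-one F2. Deprotonation with LDA in THF at −78 °C should give lithium (4R,5R)-4-(3,4-dimethoxybenzyl)-5-(l-menthyloxy)-4,5-dihydrofuran-2-olate F3, which is alkylated with 5 anti to the C4 benzyl group (classical trans-selective alkylation of a β-substituted butyrolactone enolate). The fallback comes back to the route at 9.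

Step 3. Hydrogenolysis of the C–S bonds at the hindered quaternary carbon may stay incomplete, or the lactone acetal may be opened or transesterified on the basic nickel surface in ethanol. The fallback removes the sulfur last, from a substrate that carries neither lactone nor acetal. It sets out from 8: LiAlH4 in THF should give (2R,3R)-2-(3,4-dimethoxybenzyl)-3-[2-(3,4-dimethoxyphenyl)-1,3-dithian-2-yl]butane-1,4-diol F4 with loss of the auxiliary. Mitsunobu cyclodehydration (PPh3, DIAD) should give (3R,4R)-3-(3,4-dimethoxybenzyl)-4-[2-(3,4-dimethoxyphenyl)-1,3-dithian-2-yl]tetrahydrofuran F5. Desulfurization of this robust ether with nickel boride (NiCl2·6H2O, NaBH4, MeOH–THF) comes back to the route at 11.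

Step 4. The one-pot reduction may stall after the first hydride transfer if the hemiacetal aluminate does not collapse, which would leave lactol and menthyl acetal alcohols in place of the diol. The fallback reduces the two carbonyl-level carbons in separate stages. It sets out from 9: NaBH4 in aqueous-ethanolic KOH opens the acetal lactone and reduces the liberated aldehyde in situ to potassium (2R,3R)-2,3-bis(3,4-dimethoxybenzyl)-4-hydroxybutanoate F6 (not isolated). Acidification should close this to the trans lactone (3R,4R)-3,4-bis(3,4-dimethoxybenzyl)dihydrofuran-2(3H)-one F7, which can be purified by crystallization. LiAlH4 reduction of this simple lactone comes back to the route at 10.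

**Further compounds**

F1 | step 2 | (4R,5R)-4-[2-(3,4-dimethoxyphenyl)-1,3-dithian-2-yl]-5-(l-menthyloxy)dihydrofuran-2(3H)-one | O=C1C[C@@H](C2(c3ccc(OC)c(OC)c3)SCCCS2)[C@H](O[C@@H]2C[C@H](C)CC[C@H]2C(C)C)O1
F2 | step 2 | (4R,5R)-4-(3,4-dimethoxybenzyl)-5-(l-menthyloxy)dihydrofuran-2(3H)-one | O=C1C[C@@H](Cc2ccc(OC)c(OC)c2)[C@H](O[C@@H]2C[C@H](C)CC[C@H]2C(C)C)O1
F3 | step 2 | lithium (4R,5R)-4-(3,4-dimethoxybenzyl)-5-(l-menthyloxy)-4,5-dihydrofuran-2-olate | [Li]OC1=C[C@@H](Cc2ccc(OC)c(OC)c2)[C@H](O[C@@H]2C[C@H](C)CC[C@H]2C(C)C)O1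
F4 | step 3 | (2R,3R)-2-(3,4-dimethoxybenzyl)-3-[2-(3,4-dimethoxyphenyl)-1,3-dithian-2-yl]butane-1,4-diol | OC[C@H](Cc1ccc(OC)c(OC)c1)[C@@H](C1(c2ccc(OC)c(OC)c2)SCCCS1)CO
F5 | step 3 | (3R,4R)-3-(3,4-dimethoxybenzyl)-4-[2-(3,4-dimethoxyphenyl)-1,3-dithian-2-yl]tetrahydrofuran | COc1ccc(C[C@H]2COC[C@@H]2C2(c3ccc(OC)c(OC)c3)SCCCS2)cc1OC
F6 | step 4 | potassium (2R,3R)-2,3-bis(3,4-dimethoxybenzyl)-4-hydroxybutanoate | [K+].[O-]C(=O)[C@H](Cc1ccc(OC)c(OC)c1)[C@@H](Cc1ccc(OC)c(OC)c1)CO
F7 | step 4 | (3R,4R)-3,4-bis(3,4-dimethoxybenzyl)dihydrofuran-2(3H)-one | O=C1[C@H](Cc2ccc(OC)c(OC)c2)[C@@H](Cc2ccc(OC)c(OC)c2)CO1
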